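**Assumptions:** 2-bromo-3,3-dimethoxyprop-1-ene (12) is taken as purchasable. In step 9 whichever antipode of the amine gives the less soluble salt with the required enantiomer is used.

## Retrosynthetic overview

1. The tertiary acetate C–O bond is made last by a Baeyer–Villiger 1,2-shift (ring carbon migrates from the acetyl carbon to oxygen, with retention) of a 2-acetyl-2-methyl decalin keto diacid.
2. That keto diacid comes from a bicyclic keto acetal ester (ester and acetal hydrolysis, aldehyde oxidation), with a classical resolution supplying the single enantiomer.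
3. Both rings come from one radical cascade on an acyclic triene β-keto ester: ring A closes first, ring B second, then the acetyl group moves from the side chain to the ring-B radical.
4. The triene is assembled linearly by two zirconium-catalysed carboalumination/iodination steps, three Negishi couplings and a Claisen-type acetylation.

## Route

Step 1
Reactants: 1 5-iodopent-1-yne
Product: 3 (1E)-1,5-diiodo-2-methylpent-1-ene, via alkenyldimethylalane 2 (not isolated)
Conditions: Me3Al (2.5 equiv), Cp2ZrCl2 (0.25 equiv), CH2Cl2, 0 °C to rt; then I2, THF, −30 to 0 °C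
Reagents that add atoms: trimethylaluminium C[Al](C)C; iodine II
Why: Negishi carboalumination adds Me and Al syn across the terminal alkyne (Me on the internal carbon) and iodinolysis of C–Al with retention fixes the E alkene; the primary alkyl iodide is inert to Me3Al at room temperature.

Step 2
Reactants: 3 (1E)-1,5-diiodo-2-methylpent-1-ene; 4 4-bromobut-1-yne
Product: 6 (5E)-9-iodo-6-methylnon-5-en-1-yne, via but-3-yn-1-ylzinc bromide 5 (not isolated)
Conditions: 4, Zn dust, I2 (5 mol %), DMA, 70 °C; then 3, Pd(PPh3)4 (5 mol %), THF, rt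
Reagents that add atoms: none
Why: Negishi sp2–sp3 coupling; zerovalent palladium inserts only into the alkenyl C–I bond, so the alkyl iodide survives and the alkene geometry is retained.

Step 3
Reactants: 6 (5E)-9-iodo-6-methylnon-5-en-1-yne
Product: 8 (1E,5E)-1,9-diiodo-2,6-dimethylnona-1,5-diene, via dienyldimethylalane 7 (not isolated)
Conditions: Me3Al (2.5 equiv), Cp2ZrCl2 (0.25 equiv), CH2Cl2, 0 °C to rt; then I2, THF, −30 to 0 °C
Reagents that add atoms: trimethylaluminium C[Al](C)C; iodine II
Why: Second Negishi carboalumination/iodinolysis; only the terminal alkyne reacts and the second E-trisubstituted alkene is set by syn addition.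

Step 4
Reactants: 8 (1E,5E)-1,9-diiodo-2,6-dimethylnona-1,5-diene; 9 methyl 3-bromopropanoate
Product: 11 methyl (4E,8E)-12-iodo-5,9-dimethyldodeca-4,8-dienoate, via (3-methoxy-3-oxopropyl)zinc bromide 10 (not isolated)
Conditions: 9, Zn dust, I2 (5 mol %), DMA, 70 °C; then 8, PdCl2(dppf) (5 mol %), THF, 40 °C
Reagents that add atoms: none
Why: Negishi coupling of the zinc homoenolate at the alkenyl iodide only, with retention of geometry.

Step 5
Reactants: 11 methyl (4E,8E)-12-iodo-5,9-dimethyldodeca-4,8-dienoate; 12 2-bromo-3,3-dimethoxyprop-1-ene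
Product: 14 methyl (4E,8E)-13-(dimethoxymethyl)-5,9-dimethyltetradeca-4,8,13-trienoate, via alkylzinc iodide 13 (not isolated)
Conditions: Zn dust, LiCl, THF, 40 °C; then 12, Pd2(dba)3 (2.5 mol %), SPhos (10 mol %), THF, 50 °C
Reagents that add atoms: none
Why: Direct zinc insertion into the primary iodide (ester tolerated) followed by Negishi coupling with the vinyl bromide installs the 1,1-disubstituted alkene that carries the masked carboxyl group.

Step 6
Reactants: 14 methyl (4E,8E)-13-(dimethoxymethyl)-5,9-dimethyltetradeca-4,8,13-trienoate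
Product: 16 methyl (4E,8E)-2-acetyl-13-(dimethoxymethyl)-5,9-dimethyltetradeca-4,8,13-trienoate, via lithium enolate 15 (not isolated)
Conditions: LiN(i-Pr)2 (1.15 equiv), THF, −78 °C; MeC(O)N(OMe)Me, −78 to 0 °C; aq NH4Cl
Reagents that add atoms: N-methoxy-N-methylacetamide CC(=O)N(C)OC
Why: Claisen-type C-acylation of the ester enolate; the chelated tetrahedral adduct of the Weinreb amide prevents double acylation.

Step 7
Reactants: 16 methyl (4E,8E)-2-acetyl-13-(dimethoxymethyl)-5,9-dimethyltetradeca-4,8,13-trienoate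
Product: 17 rac-methyl 3-[(1R,2R,4aR,5R,8aS)-2-acetyl-5-(dimethoxymethyl)-2,5,8a-trimethyldecahydronaphthalen-1-yl]propanoate
Conditions: Fe(acac)3 (iron tris(acetylacetonate), 0.3 equiv), PhSiH3 (2.5 equiv), MeOH/THF 4:1, 0.01 M, 60 °C, slow addition of 16
Reagents that add atoms: none
Why: Proposed new method: the iron hydride from Fe(acac)3 and PhSiH3 delivers H• to the terminal CH2 of the 1,1-disubstituted alkene (Mukaiyama-type hydrogen-atom transfer); the tertiary radical beside the acetal closes ring A by 6-endo attack on the first E-alkene and the next tertiary radical closes ring B the same way through a chair–chair array (bulky CH(OMe)2 equatorial, both ring methyls axial, trans fusion, side chain equatorial); the ring-B radical then adds 5-exo to the acetyl C=O on the face away from the angular methyl and the alkoxy radical fragments to the ester-stabilised radical, which divalent iron reduces and methanol protonates, so the acetyl group ends on the quaternary ring carbon (net 1,4-acyl shift) and all five stereocentres are set relative to each other (racemate); closest known chemistry: iron-hydride HAT-initiated radical polyene bicyclisations and the Dowd–Beckwith acyl migration through an alkoxy radical.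

Step 8
Reactants: 17 rac-methyl 3-[(1R,2R,4aR,5R,8aS)-2-acetyl-5-(dimethoxymethyl)-2,5,8a-trimethyldecahydronaphthalen-1-yl]propanoate
Product: 20 rac-3-[(1R,2R,4aR,5R,8aR)-2-acetyl-5-carboxy-2,5,8a-trimethyldecahydronaphthalen-1-yl]propanoic acid, via lithium carboxylate 18 (not isolated), via keto aldehyde acid 19 (not isolated)
Conditions: LiOH (3 equiv), THF/MeOH/H2O, rt; 2 M HCl to pH 1, rt; then t-BuOH, 2-methylbut-2-ene, NaClO2, NaH2PO4, rt
Reagents that add atoms: lithium hydroxide [Li+].[OH-]; water O; sodium chlorite [Na+].[O-]Cl=O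
Why: Ester saponification, acid hydrolysis of the acetal and Pinnick oxidation of the non-enolisable aldehyde; no stereocentre is touched.

Step 9
Reactants: 20 rac-3-[(1R,2R,4aR,5R,8aR)-2-acetyl-5-carboxy-2,5,8a-trimethyldecahydronaphthalen-1-yl]propanoic acid
Product: 21 1-phenylethan-1-aminium 3-[(1R,2R,4aR,5R,8aR)-2-acetyl-5-carboxy-2,5,8a-trimethyldecahydronaphthalen-1-yl]propanoate
Conditions: 1-phenylethylamine (0.55 equiv; the enantiomer that crystallises with the diacid of the drawn configuration), EtOAc/EtOH, 60 to 4 °C; two recrystallisations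
Reagents that add atoms: 1-phenylethylamine CC(N)c1ccccc1
Why: Classical resolution by diastereomeric salt crystallisation; the absolute configuration is selected here and the other enantiomer stays in the mother liquor.

Step 10
Reactants: 21 1-phenylethan-1-aminium 3-[(1R,2R,4aR,5R,8aR)-2-acetyl-5-carboxy-2,5,8a-trimethyldecahydronaphthalen-1-yl]propanoate
Product: 23 3-[(1R,2R,4aR,5R,8aS)-2-(acetyloxy)-5-carboxy-2,5,8a-trimethyldecahydronaphthalen-1-yl]propanoic acid, via keto diacid 22 (not isolated)
Conditions: 1 M HCl/EtOAc partition; then 3-chloroperoxybenzoic acid (3 equiv), TFA (0.3 equiv), CH2Cl2, 0 °C to rt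
Reagents that add atoms: 3-chloroperoxybenzoic acid OOC(=O)c1cccc(Cl)c1
Why: Baeyer–Villiger oxidation; in the Criegee adduct the fully substituted ring carbon migrates from carbon to oxygen in preference to methyl and with retention, so the tertiary acetate takes the configuration set in step 7 without acylating a hindered alcohol.

## Compound list

1 | 5-iodopent-1-yne | C#CCCCI | starting material
2 | [(1E)-5-iodo-2-methylpent-1-en-1-yl]dimethylalane | C/C(CCCI)=C\[Al](C)C | intermediate
3 | (1E)-1,5-diiodo-2-methylpent-1-ene | C/C(CCCI)=C\I | intermediate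
4 | 4-bromobut-1-yne | C#CCCBr | starting material
5 | but-3-yn-1-ylzinc bromide | C#CCC[Zn]Br | intermediate
6 | (5E)-9-iodo-6-methylnon-5-en-1-yne | C#CCC/C=C(\C)CCCI | intermediate
7 | [(1E,5E)-9-iodo-2,6-dimethylnona-1,5-dien-1-yl]dimethylalane | C/C(CC/C=C(\C)CCCI)=C\[Al](C)C | intermediate
8 | (1E,5E)-1,9-diiodo-2,6-dimethylnona-1,5-diene | C/C(CC/C=C(\C)CCCI)=C\I | intermediate
9 | methyl 3-bromopropanoate | COC(=O)CCBr | starting material
10 | (3-methoxy-3-oxopropyl)zinc bromide | COC(=O)CC[Zn]Br | intermediate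
11 | methyl (4E,8E)-12-iodo-5,9-dimethyldodeca-4,8-dienoate | COC(=O)CC/C=C(\C)CC/C=C(\C)CCCI | intermediate
12 | 2-bromo-3,3-dimethoxyprop-1-ene | COC(OC)C(Br)=C | starting material
13 | [(4E,8E)-12-methoxy-4,8-dimethyl-12-oxododeca-4,8-dien-1-yl]zinc iodide | COC(=O)CC/C=C(\C)CC/C=C(\C)CCC[Zn]I | intermediate
14 | methyl (4E,8E)-13-(dimethoxymethyl)-5,9-dimethyltetradeca-4,8,13-trienoate | COC(=O)CC/C=C(\C)CC/C=C(\C)CCCC(=C)C(OC)OC | intermediate
15 | lithium enolate of 14 (O-lithio ketene acetal) | COC(O[Li])=CC/C=C(\C)CC/C=C(\C)CCCC(=C)C(OC)OC | intermediate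
16 | methyl (4E,8E)-2-acetyl-13-(dimethoxymethyl)-5,9-dimethyltetradeca-4,8,13-trienoate (C-2 racemic) | COC(=O)C(C(C)=O)C/C=C(\C)CC/C=C(\C)CCCC(=C)C(OC)OC | intermediate
17 | rac-methyl 3-[(1R,2R,4aR,5R,8aS)-2-acetyl-5-(dimethoxymethyl)-2,5,8a-trimethyldecahydronaphthalen-1-yl]propanoate (racemate; SMILES shows the enantiomer carried on) | CC(=O)[C@]1(C)CC[C@@H]2[C@](C)(CCC[C@@]2(C)C(OC)OC)[C@H]1CCC(=O)OC | intermediate
18 | lithium rac-3-[(1R,2R,4aR,5R,8aS)-2-acetyl-5-(dimethoxymethyl)-2,5,8a-trimethyldecahydronaphthalen-1-yl]propanoate | CC(=O)[C@]1(C)CC[C@@H]2[C@](C)(CCC[C@@]2(C)C(OC)OC)[C@H]1CCC(=O)[O-].[Li+] | intermediate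
19 | rac-3-[(1R,2R,4aR,5R,8aS)-2-acetyl-5-formyl-2,5,8a-trimethyldecahydronaphthalen-1-yl]propanoic acid | CC(=O)[C@]1(C)CC[C@@H]2[C@](C)(CCC[C@@]2(C)C=O)[C@H]1CCC(=O)O | intermediate
20 | rac-3-[(1R,2R,4aR,5R,8aR)-2-acetyl-5-carboxy-2,5,8a-trimethyldecahydronaphthalen-1-yl]propanoic acid (racemate; same spatial arrangement as 17, the 8a descriptor changes only because CO2H outranks acetyl) | CC(=O)[C@]1(C)CC[C@@H]2[C@](C)(CCC[C@@]2(C)C(=O)O)[C@H]1CCC(=O)O | intermediate
21 | 1-phenylethan-1-aminium 3-[(1R,2R,4aR,5R,8aR)-2-acetyl-5-carboxy-2,5,8a-trimethyldecahydronaphthalen-1-yl]propanoate (single diastereomer; hand of the amine not drawn here, in step 9 or in F5) | CC(=O)[C@]1(C)CC[C@@H]2[C@](C)(CCC[C@@]2(C)C(=O)O)[C@H]1CCC(=O)[O-].CC([NH3+])c1ccccc1 | intermediate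
22 | 3-[(1R,2R,4aR,5R,8aR)-2-acetyl-5-carboxy-2,5,8a-trimethyldecahydronaphthalen-1-yl]propanoic acid (single enantiomer) | CC(=O)[C@]1(C)CC[C@@H]2[C@](C)(CCC[C@@]2(C)C(=O)O)[C@H]1CCC(=O)O | intermediate
23 | 3-[(1R,2R,4aR,5R,8aS)-2-(acetyloxy)-5-carboxy-2,5,8a-trimethyldecahydronaphthalen-1-yl]propanoic acid | CC(=O)O[C@]1(C)CC[C@@H]2[C@](C)(CCC[C@@]2(C)C(=O)O)[C@H]1CCC(=O)O | target

## Step count and risks

Total steps: 10. Longest linear sequence: 10 steps (1 to 23).

**Step 7 (new radical cascade).** It can fail through hydrogen-atom transfer to one of the trisubstituted alkenes, 1,5-hydrogen transfer from the acidic C–H of the β-keto ester to the ring-B radical, or premature reduction of a tertiary radical. The fallback uses known reaction types, sets out from 16 and comes back at 23. The bicyclisation of 16 is run in the radical–polar crossover mode (Co(salen), C16H14CoN2O2, with N-fluoro-2,4,6-trimethylpyridinium tetrafluoroborate and PhSiH3), so that the ring-B cation is captured by the enol oxygen of the β-keto ester. This gives the tricyclic enol ether methyl 7-(dimethoxymethyl)-3,4a,7,10a-tetramethyl-4a,5,6,6a,7,8,9,10,10a,10b-decahydro-1H-benzo[f]chromene-2-carboxylate (racemic, ring configuration as in 17) F1. Aqueous HCl in THF opens the enol ether and the acetal to methyl 2-acetyl-3-[rac-(1R,2R,4aR,5R,8aS)-5-formyl-2-hydroxy-2,5,8a-trimethyldecahydronaphthalen-1-yl]propanoate F2. DBU in MeCN then moves the acetyl group to the tertiary alkoxide by a retro-Claisen transfer, giving methyl 3-[rac-(1R,2R,4aR,5R,8aS)-2-(acetyloxy)-5-formyl-2,5,8a-trimethyldecahydronaphthalen-1-yl]propanoate F3. LiOH (1.1 equiv, 0 °C) followed by Pinnick oxidation gives racemic 23 F4. Crystallisation with 1-phenylethylamine, its enantiomer chosen to precipitate the required diacid, gives the 1-phenylethan-1-aminium salt of 23 F5, and 1 M HCl releases 23.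

**Step 9 (resolution).** The salts may not separate well. The fallback sets out from 20 and comes back at 22. The unhindered side-chain acid of 20 is esterified with (S)-1-phenylethanol (EDC hydrochloride, DMAP, CH2Cl2) and the two diastereomeric esters are separated on silica. The ester of the required enantiomer, (1S)-1-phenylethyl 3-[(1R,2R,4aR,5R,8aR)-2-acetyl-5-carboxy-2,5,8a-trimethyldecahydronaphthalen-1-yl]propanoate F6, is cleaved by hydrogenolysis (H2, palladium on carbon, EtOAc) to 22, which enters step 10 at the oxidation.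

**Step 2 (zinc reagent with a free alkyne C–H).** The reagent may quench itself or add to its own alkyne. The fallback sets out from 3 and comes back at 6. Compound 3 is coupled under the same palladium catalysis with the silyl-capped reagent [4-(trimethylsilyl)but-3-yn-1-yl]zinc bromide F7, made from (4-bromobut-1-yn-1-yl)trimethylsilane and zinc. This gives trimethyl[(5E)-9-iodo-6-methylnon-5-en-1-yn-1-yl]silane F8, and K2CO3 in MeOH removes silicon to give 6.

## Further compounds

F1 | step 7 | methyl 7-(dimethoxymethyl)-3,4a,7,10a-tetramethyl-4a,5,6,6a,7,8,9,10,10a,10b-decahydro-1H-benzo[f]chromene-2-carboxylate (racemic, ring configuration as in 17) | COC(=O)C1=C(C)O[C@]2(C)CC[C@@H]3[C@](C)(CCC[C@@]3(C)C(OC)OC)[C@H]2C1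
F2 | step 7 | methyl 2-acetyl-3-[rac-(1R,2R,4aR,5R,8aS)-5-formyl-2-hydroxy-2,5,8a-trimethyldecahydronaphthalen-1-yl]propanoate | C[C@@]1(O)CC[C@@H]2[C@](C)(CCC[C@@]2(C)C=O)[C@H]1CC(C(C)=O)C(=O)OC
F3 | step 7 | methyl 3-[rac-(1R,2R,4aR,5R,8aS)-2-(acetyloxy)-5-formyl-2,5,8a-trimethyldecahydronaphthalen-1-yl]propanoate | CC(=O)O[C@]1(C)CC[C@@H]2[C@](C)(CCC[C@@]2(C)C=O)[C@H]1CCC(=O)OC
F4 | step 7 | racemic 3-[(1R,2R,4aR,5R,8aS)-2-(acetyloxy)-5-carboxy-2,5,8a-trimethyldecahydronaphthalen-1-yl]propanoic acid | CC(=O)O[C@]1(C)CC[C@@H]2[C@](C)(CCC[C@@]2(C)C(=O)O)[C@H]1CCC(=O)O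
F5 | step 7 | 1-phenylethan-1-aminium 3-[(1R,2R,4aR,5R,8aS)-2-(acetyloxy)-5-carboxy-2,5,8a-trimethyldecahydronaphthalen-1-yl]propanoate | CC(=O)O[C@]1(C)CC[C@@H]2[C@](C)(CCC[C@@]2(C)C(=O)O)[C@H]1CCC(=O)[O-].CC([NH3+])c1ccccc1
F6 | step 9 | (1S)-1-phenylethyl 3-[(1R,2R,4aR,5R,8aR)-2-acetyl-5-carboxy-2,5,8a-trimethyldecahydronaphthalen-1-yl]propanoate | CC(=O)[C@]1(C)CC[C@@H]2[C@](C)(CCC[C@@]2(C)C(=O)O)[C@H]1CCC(=O)O[C@@H](C)c1ccccc1
F7 | step 2 | [4-(trimethylsilyl)but-3-yn-1-yl]zinc bromide | C[Si](C)(C)C#CCC[Zn]Br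
F8 | step 2 | trimethyl[(5E)-9-iodo-6-methylnon-5-en-1-yn-1-yl]silane | C[Si](C)(C)C#CCC/C=C(\C)CCCI
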